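The route rests on cutting the C5–C1′ bond of the cyclohexenone ring (C1 carbonyl carbon, C2 methoxy carbon, C4 carbinol carbon, C5, C6 methyl-bearing carbon). Because the C4 oxygen and C1′ sit cis on neighbouring ring carbons, a CH2 radical tied through silicon to that oxygen can be delivered to C5, the β-carbon of a C1/C6 enone. One 5-exo closure forms C5–C1′, a temporary oxasilolane ring and the C4/C5 cis relation; base equilibration in the same flask turns C6 trans. The precursor is the (bromomethyl)dimethylsilyl ether of (S)-4-hydroxy-2-methylcyclohex-2-enone. Tamao oxidation, an acetonide that locks C6, methoxy-enone construction and a nickel-catalysed alkenylation finish the target.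

Key step: step 7

Remark: ring atoms keep the target numbering in every intermediate (C1 carbonyl carbon, C4 carbinol carbon, C6 methyl-bearing carbon, C1′ first side-chain carbon). The (R,R)-amide of step 1 is assumed, by analogy with the deprotonation of 4-tert-butylcyclohexanone, to give the (S)-enolate; its enantiomer would be used if the sense proved opposite.

Step 1
Reactants: 1 4-(tert-butyldimethylsilyloxy)cyclohexan-1-one
Product: 3 (S)-tert-butyldimethyl{[4-(trimethylsilyloxy)cyclohex-3-en-1-yl]oxy}silane, via lithium enolate 2 (not isolated)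
Conditions: (R,R)-bis(1-phenylethyl)amine, n-BuLi, LiCl, TMSCl (present from the start), THF, −100 → −78 °C
Reagents that add atoms: chlorotrimethylsilane, C[Si](C)(C)Cl
Why: Enantioselective deprotonation of a prochiral 4-substituted cyclohexanone by a chiral lithium amide with in situ silyl trapping, in which the base distinguishes the two enantiotopic axial α-hydrogens and thereby makes C4 a stereocentre of (S) configuration.

Step 2
Reactants: 3 (S)-tert-butyldimethyl{[4-(trimethylsilyloxy)cyclohex-3-en-1-yl]oxy}silane
Product: 4 (S)-4-(tert-butyldimethylsilyloxy)cyclohex-2-en-1-one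
Conditions: Pd(OAc)2 (10 mol%), O2 (1 atm), DMSO, rt
Reagents that add atoms: none
Why: Saegusa–Ito oxidation, in which divalent palladium takes over the enol silane as a palladium enolate and β-hydride elimination places the double bond on the side fixed in step 1, while O2 returns zerovalent palladium to the cycle and C4 is not touched.

Step 3
Reactants: 4 (S)-4-(tert-butyldimethylsilyloxy)cyclohex-2-en-1-one
Product: 5 (S)-4-(tert-butyldimethylsilyloxy)-2-iodocyclohex-2-en-1-one
Conditions: I2, pyridine, CH2Cl2, 0 °C → rt
Reagents that add atoms: iodine, [I][I]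
Why: α-Iodination of a cyclic enone by a Baylis–Hillman-type sequence, in which pyridine adds reversibly to the β-carbon C5, the enolate is iodinated at C6 and pyridine is expelled.

Step 4
Reactants: 5 (S)-4-(tert-butyldimethylsilyloxy)-2-iodocyclohex-2-en-1-one
Product: 6 (S)-4-(tert-butyldimethylsilyloxy)-2-methylcyclohex-2-en-1-one
Conditions: SnMe4, Pd(PhCN)2Cl2 (5 mol%), AsPh3 (10 mol%), CuI (10 mol%), NMP, 80 °C
Reagents that add atoms: tetramethylstannane, C[Sn](C)(C)C
Why: Stille coupling of the α-iodoenone (insertion of zerovalent palladium into C–I, copper-assisted methyl transfer from tin, reductive elimination), run without base so that the γ-silyloxy enone is not exposed to enolisation.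

Step 5
Reactants: 6 (S)-4-(tert-butyldimethylsilyloxy)-2-methylcyclohex-2-en-1-one
Product: 7 (S)-4-hydroxy-2-methylcyclohex-2-en-1-one
Conditions: 48% aq. HF, MeCN, 0 °C → rt
Reagents that add atoms: none
Why: Acidic fluoride cleavage of the silyl ether, chosen because a free γ-hydroxy enone drifts towards the 1,4-dione under basic desilylation conditions.

Step 6
Reactants: 7 (S)-4-hydroxy-2-methylcyclohex-2-en-1-one; 8 (bromomethyl)chlorodimethylsilane
Product: 9 (S)-4-[(bromomethyl)dimethylsilyloxy]-2-methylcyclohex-2-en-1-one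
Conditions: Et3N, DMAP (cat.), CH2Cl2, 0 °C; filtered, concentrated and used at once
Reagents that add atoms: none
Why: O-Silylation of the secondary alcohol at the Si–Cl bond, which is far more electrophilic than the C–Br bond, places the radical precursor on the C4 oxygen without touching the stereocentre.

Step 7
Reactants: 9 (S)-4-[(bromomethyl)dimethylsilyloxy]-2-methylcyclohex-2-en-1-one
Product: 11 (3aR,4R,7aS)-2,2,4-trimethylhexahydro-1,2-benzoxasilol-5(3H)-one (cis-fused oxasilolane ketone; C6 methyl trans to C1′), via cis-methyl oxasilolane ketone 10 (not isolated)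
Conditions: Bu3SnH (1.3 equiv) and AIBN (0.1 equiv) added over 6 h by syringe pump, benzene (0.01 M), reflux; then DBU (1.5 equiv), 80 °C; MeCN/hexane partition, used crude
Reagents that add atoms: none
Why: Bu3Sn• abstracts bromine from 9, the nucleophilic α-silylmethyl radical held on the C4 oxygen adds to C5, the electron-poor β-carbon of the C1/C6 enone, and the C6 α-keto radical then takes hydrogen from Bu3SnH and carries the chain. The closest known reaction type is the tin hydride cyclisation of (bromomethyl)dimethylsilyl ethers of cyclic allylic alcohols, the standard silicon-tethered way to place a one-carbon unit next to a hydroxyl group. The single ring closed, the 1-oxa-2-silacyclopentane O–Si–C1′–C5–C4, forms by 5-exo-trig closure and can only be cis-fused to the six-membered ring, so C5 is set by the C4 stereocentre because the three-atom O–Si–CH2 tether cannot reach the far face. C6 is first set by hydrogen transfer on the convex face, anti to C1′, which should give mainly the cis-methyl ketone 10; DBU then equilibrates C6 through the enolate, and the trans ketone 11 should predominate because it can hold both C1′ and the methyl group equatorial with only the small C4 oxygen axial, whereas 10 must place C1′ axial or the methyl group syn-axial to O4. The step needs 5-exo attack at C5 to beat 6-endo attack at C6 and premature reduction of the first radical, and this is secured by the polarity match with the enone β-carbon, by the methyl group that shields C6, and by slow addition of the hydride to a dilute solution.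

Step 8
Reactants: 11 (3aR,4R,7aS)-2,2,4-trimethylhexahydro-1,2-benzoxasilol-5(3H)-one (crude)
Product: 12 (2R,3S,4S)-4-hydroxy-3-(hydroxymethyl)-2-methylcyclohexan-1-one
Conditions: 30% H2O2, KF, KHCO3, THF/MeOH (1:1), rt
Reagents that add atoms: hydrogen peroxide, OO
Why: Tamao–Kumada oxidation, in which fluoride-activated silicon takes up hydroperoxide and C1′ migrates from silicon to oxygen with retention, so that the tether becomes the C1′ hydroxyl, the C4 hydroxyl is freed and the C4/C5 cis relation is kept.

Step 9
Reactants: 12 (2R,3S,4S)-4-hydroxy-3-(hydroxymethyl)-2-methylcyclohexan-1-one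
Product: 13 (4aS,5R,8aS)-2,2,5-trimethyl-4a,7,8,8a-tetrahydro-4H-1,3-benzodioxin-6(5H)-one
Conditions: 2-methoxypropene, PPTS (cat.), CH2Cl2, 0 °C; then K2CO3, MeOH, rt
Reagents that add atoms: 2-methoxypropene, COC(C)=C
Why: Acetonide formation across the cis-1,3-diol gives a cis-fused 1,3-dioxane whose axial ketal methyl forces carbocycle C3 equatorial on the dioxane, hence O4 axial and C1′ equatorial on the carbocycle, so a cis C6 methyl would be syn-axial to O4 and the K2CO3 stage holds or restores the trans (6R) configuration under thermodynamic control, whatever erosion C6 has suffered in steps 7 and 8.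

Step 10
Reactants: 13 (4aS,5R,8aS)-2,2,5-trimethyl-4a,7,8,8a-tetrahydro-4H-1,3-benzodioxin-6(5H)-one
Product: 15 (4aS,5R,8aS)-2,2,5-trimethyl-4a,8a-dihydro-4H-1,3-benzodioxin-6(5H)-one, via lithium enolate 14 (not isolated)
Conditions: LiN(i-Pr)2, THF, −78 °C; then N-tert-butylbenzenesulfinimidoyl chloride, −78 °C
Reagents that add atoms: none
Why: Mukaiyama dehydrogenation, in which the kinetic enolate forms at the C2 methylene and not at the hindered C6 methine (so C6 is undisturbed), attacks sulfur of the reagent and loses the sulfenamide by syn-elimination at low temperature to give the C2=C3 enone.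

Step 11
Reactants: 15 (4aS,5R,8aS)-2,2,5-trimethyl-4a,8a-dihydro-4H-1,3-benzodioxin-6(5H)-one
Product: 16 (4aS,5R,8aR)-7-iodo-2,2,5-trimethyl-4a,8a-dihydro-4H-1,3-benzodioxin-6(5H)-one
Conditions: I2, pyridine, CH2Cl2, 0 °C → rt
Reagents that add atoms: iodine, [I][I]
Why: α-Iodination of the enone at C2 by the same pyridine addition, iodination and elimination sequence as in step 3, which works on enones with an unsubstituted β-carbon such as C3.

Step 12
Reactants: 16 (4aS,5R,8aR)-7-iodo-2,2,5-trimethyl-4a,8a-dihydro-4H-1,3-benzodioxin-6(5H)-one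
Product: 17 (4aS,5R,8aR)-7-methoxy-2,2,5-trimethyl-4a,8a-dihydro-4H-1,3-benzodioxin-6(5H)-one
Conditions: CuI (10 mol%), 3,4,7,8-tetramethyl-1,10-phenanthroline (20 mol%), Cs2CO3, MeOH (10 equiv), toluene, 80 °C
Reagents that add atoms: methanol, CO
Why: Ullmann-type C–O coupling of an alkenyl iodide with methanol at phenanthroline-ligated monovalent copper, helped here by the acetonide, which holds H4 out of alignment with the enone π system (suppressing γ-deprotonation) and makes any epimerisation at C6 return to the favoured trans isomer.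

Step 13
Reactants: 17 (4aS,5R,8aR)-7-methoxy-2,2,5-trimethyl-4a,8a-dihydro-4H-1,3-benzodioxin-6(5H)-one
Product: 18 (4R,5S,6R)-4-hydroxy-5-(hydroxymethyl)-2-methoxy-6-methylcyclohex-2-en-1-one
Conditions: PPTS (cat.), MeOH, rt
Reagents that add atoms: none
Why: Acid-catalysed transketalisation to methanol removes the 1,3-dioxane acetonide under conditions too mild to hydrolyse the α-methoxy enone or to enolise C6.

Step 14
Reactants: 18 (4R,5S,6R)-4-hydroxy-5-(hydroxymethyl)-2-methoxy-6-methylcyclohex-2-en-1-one
Product: 19 (4S,5R,6R)-4-hydroxy-5-(iodomethyl)-2-methoxy-6-methylcyclohex-2-en-1-one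
Conditions: I2, PPh3, imidazole, CH2Cl2, 0 °C
Reagents that add atoms: iodine, [I][I]
Why: Appel-type iodination, which picks the primary C1′ hydroxyl over the hindered secondary C4 hydroxyl and stays close to neutral, so that the γ-iodo ketone is not enolised at C6 and cannot close to a cyclopropane.

Step 15
Reactants: 20 geranylacetone, (5E)-6,10-dimethylundeca-5,9-dien-2-one
Product: 24 (5E)-6,10-dimethylundeca-5,9-dien-1-yne, via lithium enolate 21 (not isolated), via enol phosphate 22 (not isolated), via lithium acetylide 23 (not isolated)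
Conditions: LiN(i-Pr)2 (1.05 equiv), THF, −78 °C; ClP(O)(OEt)2; then LiN(i-Pr)2 (2.3 equiv), −78 °C → rt; H2O
Reagents that add atoms: none
Why: One-pot conversion of a methyl ketone into a terminal alkyne by kinetic enolisation at the methyl group, O-phosphorylation and base-induced elimination of diethyl phosphate, which leaves the trisubstituted alkenes untouched.

Step 16
Reactants: 24 (5E)-6,10-dimethylundeca-5,9-dien-1-yne
Product: 26 (1E,5E)-1-bromo-2,6,10-trimethylundeca-1,5,9-triene, via alkenylalane 25 (not isolated)
Conditions: Me3Al, Cp2ZrCl2 (25 mol%), CH2Cl2, 0 °C → rt; then NBS, THF, −30 °C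
Reagents that add atoms: trimethylaluminium, C[Al](C)C; N-bromosuccinimide, O=C1CCC(=O)N1Br
Why: Zirconium-catalysed carboalumination adds methyl and aluminium syn across the alkyne with methyl on the internal carbon, and bromodealumination proceeds with retention, which fixes the (E) geometry of the future C2′=C3′ bond.

Step 17
Reactants: 19 (4S,5R,6R)-4-hydroxy-5-(iodomethyl)-2-methoxy-6-methylcyclohex-2-en-1-one; 26 (1E,5E)-1-bromo-2,6,10-trimethylundeca-1,5,9-triene
Product: 27 (4R,5R,6R)-4-hydroxy-2-methoxy-6-methyl-5-[(2E,6E)-3,7,11-trimethyldodeca-2,6,10-trien-1-yl]cyclohex-2-en-1-one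
Conditions: NiBr2·DME (10 mol%; DME = 1,2-dimethoxyethane), 4,4′-di-tert-butyl-2,2′-bipyridine (12 mol%), Zn dust, NaI, DMA, 25 °C
Reagents that add atoms: none
Why: Nickel-catalysed reductive cross-electrophile coupling of a primary alkyl iodide with an alkenyl bromide, in which the bromide adds to zerovalent nickel with retention of the E geometry, the C1′ radical from the iodide is captured and reductive elimination forms C1′–C2′ under non-basic conditions that tolerate the free hydroxyl and the ketone, so C4, C5 and C6 stay as set.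

Compound list
1 | 4-(tert-butyldimethylsilyloxy)cyclohexan-1-one | O=C1CCC(O[Si](C)(C)C(C)(C)C)CC1 | starting material
2 | lithium (4S)-4-(tert-butyldimethylsilyloxy)cyclohex-1-en-1-olate | [Li]OC1=CC[C@@H](O[Si](C)(C)C(C)(C)C)CC1 | intermediate
3 | (S)-tert-butyldimethyl{[4-(trimethylsilyloxy)cyclohex-3-en-1-yl]oxy}silane | C[Si](C)(C)OC1=CC[C@@H](O[Si](C)(C)C(C)(C)C)CC1 | intermediate
4 | (S)-4-(tert-butyldimethylsilyloxy)cyclohex-2-en-1-one | O=C1CC[C@H](O[Si](C)(C)C(C)(C)C)C=C1 | intermediate
5 | (S)-4-(tert-butyldimethylsilyloxy)-2-iodocyclohex-2-en-1-one | O=C1CC[C@H](O[Si](C)(C)C(C)(C)C)C=C1[I] | intermediate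
6 | (S)-4-(tert-butyldimethylsilyloxy)-2-methylcyclohex-2-en-1-one | O=C1CC[C@H](O[Si](C)(C)C(C)(C)C)C=C1C | intermediate
7 | (S)-4-hydroxy-2-methylcyclohex-2-en-1-one | O=C1CC[C@H](O)C=C1C | intermediate
8 | (bromomethyl)chlorodimethylsilane | C[Si](C)(Cl)CBr | starting material
9 | (S)-4-[(bromomethyl)dimethylsilyloxy]-2-methylcyclohex-2-en-1-one | O=C1CC[C@H](O[Si](C)(C)CBr)C=C1C | intermediate
10 | (3aR,4S,7aS)-2,2,4-trimethylhexahydro-1,2-benzoxasilol-5(3H)-one (cis-fused; methyl cis to C1′; kinetic C6 epimer of 11) | O=C1CC[C@@H]2O[Si](C)(C)C[C@@H]2[C@@H]1C | intermediate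
11 | (3aR,4R,7aS)-2,2,4-trimethylhexahydro-1,2-benzoxasilol-5(3H)-one (cis-fused; methyl trans to C1′) | O=C1CC[C@@H]2O[Si](C)(C)C[C@@H]2[C@H]1C | intermediate
12 | (2R,3S,4S)-4-hydroxy-3-(hydroxymethyl)-2-methylcyclohexan-1-one | O=C1CC[C@H](O)[C@H](CO)[C@H]1C | intermediate
13 | (4aS,5R,8aS)-2,2,5-trimethyl-4a,7,8,8a-tetrahydro-4H-1,3-benzodioxin-6(5H)-one | O=C1CC[C@@H]2OC(C)(C)OC[C@@H]2[C@H]1C | intermediate
14 | lithium enolate of 13 at C1/C2 | [Li]OC1=CC[C@@H]2OC(C)(C)OC[C@@H]2[C@H]1C | intermediate
15 | (4aS,5R,8aS)-2,2,5-trimethyl-4a,8a-dihydro-4H-1,3-benzodioxin-6(5H)-one | O=C1C=C[C@@H]2OC(C)(C)OC[C@@H]2[C@H]1C | intermediate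
16 | (4aS,5R,8aR)-7-iodo-2,2,5-trimethyl-4a,8a-dihydro-4H-1,3-benzodioxin-6(5H)-one | O=C1C([I])=C[C@@H]2OC(C)(C)OC[C@@H]2[C@H]1C | intermediate
17 | (4aS,5R,8aR)-7-methoxy-2,2,5-trimethyl-4a,8a-dihydro-4H-1,3-benzodioxin-6(5H)-one | O=C1C(OC)=C[C@@H]2OC(C)(C)OC[C@@H]2[C@H]1C | intermediate
18 | (4R,5S,6R)-4-hydroxy-5-(hydroxymethyl)-2-methoxy-6-methylcyclohex-2-en-1-one | O=C1C(OC)=C[C@H](O)[C@H](CO)[C@H]1C | intermediate
19 | (4S,5R,6R)-4-hydroxy-5-(iodomethyl)-2-methoxy-6-methylcyclohex-2-en-1-one | O=C1C(OC)=C[C@H](O)[C@H](C[I])[C@H]1C | intermediate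
20 | geranylacetone, (5E)-6,10-dimethylundeca-5,9-dien-2-one | CC(=O)CC/C=C(\C)CCC=C(C)C | starting material
21 | lithium (5E)-6,10-dimethylundeca-1,5,9-trien-2-olate | [Li]OC(=C)CC/C=C(\C)CCC=C(C)C | intermediate
22 | diethyl (5E)-6,10-dimethylundeca-1,5,9-trien-2-yl phosphate | C=C(OP(=O)(OCC)OCC)CC/C=C(\C)CCC=C(C)C | intermediate
23 | lithium (5E)-6,10-dimethylundeca-5,9-dien-1-yn-1-ide | [Li]C#CCC/C=C(\C)CCC=C(C)C | intermediate
24 | (5E)-6,10-dimethylundeca-5,9-dien-1-yne | C#CCC/C=C(\C)CCC=C(C)C | intermediate
25 | dimethyl[(1E,5E)-2,6,10-trimethylundeca-1,5,9-trien-1-yl]alumane | C[Al](C)/C=C(\C)CC/C=C(\C)CCC=C(C)C | intermediate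
26 | (1E,5E)-1-bromo-2,6,10-trimethylundeca-1,5,9-triene | Br/C=C(\C)CC/C=C(\C)CCC=C(C)C | intermediate
27 | (4R,5R,6R)-4-hydroxy-2-methoxy-6-methyl-5-[(2E,6E)-3,7,11-trimethyldodeca-2,6,10-trien-1-yl]cyclohex-2-en-1-one | COC1=C[C@H](O)[C@H](C/C=C(\C)CC/C=C(\C)CCC=C(C)C)[C@@H](C)C1=O | target

Total step count: 17 (15 on the ring line, 2 for the alkenyl bromide).
Longest linear sequence: 15 steps (steps 1–14, then step 17).

Steps most likely to fail

Step 7. The silylmethyl radical may take hydrogen before it closes, may close 6-endo at C6, or the labile silyl ether may hydrolyse before the chain starts. The C6 equilibration in the oxasilolane may also stop short, although step 9 covers that. In that case C1′ would be brought in from the same oxygen by an ionic, alkoxide-directed conjugate addition. Setting out from 7, an excess of [(isopropoxydimethylsilyl)methyl]magnesium chloride in THF first forms the C4 magnesium alkoxide, which then guides a second equivalent to C5 on the oxygen-bearing face (directed 1,4-addition to a 4-oxido enone). Protonation of the magnesium enolate anti to C1′ should give the cis-methyl β-(silylmethyl) hydroxy ketone F1. Tamao oxidation of its C–Si bond (H2O2, KF, KHCO3) should give the cis-methyl diol F2, and 2-methoxypropene with PPTS the C6-epimeric acetonide F3. The K2CO3/MeOH stage of step 9 then inverts C6 and returns the route at acetonide 13.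

Step 12. Protodeiodination, or base-induced isomerisation of the γ-oxygenated iodoenone, may outrun C–O bond formation at copper. The methoxy group would then be introduced without a metal by the epoxy ketone route. Setting out from enone 15, nucleophilic epoxidation (H2O2, NaOH, MeOH, 0 °C) should give the 2,3-epoxy ketone F4, with the oxirane expected anti to O4 (its configuration is of no consequence). NaOMe in refluxing MeOH then opens the oxirane at C2, next to the carbonyl, to the 3-hydroxy-2-methoxy ketone F5, whose C3 hydroxyl is lost as water (E1cB), which returns the route at 17.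

Step 17. The primary iodide may simply be reduced or dimerised, or the alkenylnickel species may be used up by homocoupling, before the two partners meet at nickel. The C1′–C2′ bond would then be made by a two-electron Negishi coupling after masking the hydroxyl. Setting out from 19, silylation (TESCl, imidazole, DMF, 0 °C) gives the triethylsilyl ether F6. Zinc insertion (Zn dust, LiCl, THF, 40 °C) gives the alkylzinc iodide F7. Coupling with 26 in THF, catalysed by Pd(dppf)Cl2 (dppf = 1,1′-bis(diphenylphosphino)ferrocene), gives the triethylsilyl ether of the target F8, and HF·pyridine in THF then releases 27.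

Further compounds
F1 | step 7 | (2S,3R,4S)-4-hydroxy-3-{[dimethyl(propan-2-yloxy)silyl]methyl}-2-methylcyclohexan-1-one | O=C1CC[C@H](O)[C@H](C[Si](C)(C)OC(C)C)[C@@H]1C
F2 | step 7 | (2S,3S,4S)-4-hydroxy-3-(hydroxymethyl)-2-methylcyclohexan-1-one (C6 epimer of 12) | O=C1CC[C@H](O)[C@H](CO)[C@@H]1C
F3 | step 7 | (4aS,5S,8aS)-2,2,5-trimethyl-4a,7,8,8a-tetrahydro-4H-1,3-benzodioxin-6(5H)-one (C6 epimer of 13) | O=C1CC[C@@H]2OC(C)(C)OC[C@@H]2[C@@H]1C
F4 | step 12 | 2,3-epoxide of 15 (oxirane oxygen anti to O4) | O=C1[C@H]2O[C@H]2[C@@H]3OC(C)(C)OC[C@@H]3[C@H]1C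
F5 | step 12 | 3-hydroxy-2-methoxy ketone formed from F4 (methoxy syn to O4; hydroxyl anti) | O=C1[C@H](OC)[C@@H](O)[C@@H]2OC(C)(C)OC[C@@H]2[C@H]1C
F6 | step 17 | triethylsilyl ether of 19 | O=C1C(OC)=C[C@H](O[Si](CC)(CC)CC)[C@H](C[I])[C@H]1C
F7 | step 17 | alkylzinc iodide derived from F6 | O=C1C(OC)=C[C@H](O[Si](CC)(CC)CC)[C@H](C[Zn][I])[C@H]1C
F8 | step 17 | triethylsilyl ether of 27 | O=C1C(OC)=C[C@H](O[Si](CC)(CC)CC)[C@H](C/C=C(\C)CC/C=C(\C)CCC=C(C)C)[C@H]1C
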